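## The problem

Kanzonol T is an achiral isoflavone: there is no stereocentre to set and none that could steer another, and the only olefin geometry is the cis double bond held inside the 2,2-dimethylchromene ring. The difficulties are regiochemical. Ring A is a phloroglucinol nucleus with the 3-hydroxy-3-methylbutyl chain on C6 between the 5- and 7-oxygens and with C8 unsubstituted, so the pyranone (ring C) must be closed through the one ring A oxygen that lies para to the chain; otherwise 6- and 8-alkyl chromones form together. Ring B is a 2,2-dimethyl-2H-chromen-5-ol bound through its C6 (C1' of the isoflavone), so the 2'-hydroxyl is flanked by C1' and the chromene carbon C3', with the pyran oxygen on C4'. The hardest bond is C3–C1', which links the alpha carbon of the pyranone to an electron-rich arene carbon that has an ortho oxygen. Three groups are fragile: the tertiary carbinol, which sits two carbons from a ring bearing two phenols and in strong acid ionises to a 2,2-dimethylchroman or an alkene; the chromene olefin, which excludes hydrogenation, strong acid and free electrophilic halogen late in the route; and the pyranone, which hydroxide or unhindered amide bases open at C2. Ring A is also the most nucleophilic part of any chromone intermediate (at C8), so bromine cannot be placed on C3 by electrophilic substitution of a finished chromone. The feature that makes the key step possible is that O2' is ortho to C1' while C2, the neighbour of C3, carries only hydrogen in the target: an ester from O2' to a carboxyl on C2 holds C3 and C1' at the ends of a chain that closes a six-membered ring, C1' is the only hydrogen-bearing carbon ortho to O2', and the bridging carbon can afterwards leave as CO2.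

## Retrosynthesis

Tris-MOM ether 28 is the direct precursor of Kanzonol T (29); the cut is through three aryl O–CH2 bonds. Acetal protection is preferred to benzyl (hydrogenolysis would also reduce the chromene), allyl (lost under palladium) and silyl ethers (lost under carbonate and hydroxide), and it lets the cap on O2' leave together with the ring A groups. The forward step is the only acidic one in the route and is placed last; it must cleave three acetals faster than it ionises the tertiary carbinol.

In 28 the C2–H bond is traced back to a C2–CO2H bond (acid 27), the bridge carbon of the key step. Loss of CO2 from chromone-2-carboxylic acids is the classical exit to isoflavones, and silver catalysis lowers the temperature. A free 2'-hydroxy acid would re-close to the lactone as soon as the medium turns acidic. Lactone 24 is therefore opened with methoxide and the phenoxide 25 is capped in the same flask (26) before the ester is saponified to 27. The cap is a third MOM group, so it costs no extra step at the end.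

Lactone 24 is cut at C3–C1' to give bromo ester 23. An intermolecular Suzuki–Miyaura union at the same bond is the obvious neighbour, but it needs a ring B boron reagent flanked by an oxygen and prone to protodeboronation, and it is kept only as a reserve. The tether turns the coupling into a six-membered ring closure, needs no organometallic derivative of the electron-rich chromene, and fixes the site on ring B. The price is the bridge carbon. The forward reaction must achieve C–H metalation at C1' before the activated aryl ester is cleaved.

Ester 23 is cut at the C(=O)–O bond into acid 15 and chromenol 22, two fragments of similar size. A carbodiimide coupling suffices because the only competing hydroxyl is tertiary.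

In acid 15 the C2–CO2H bond is cut to give 3-bromochromone 13, and 13 is taken back through the O1–C2 and C3–Br bonds to acetophenone 11 by way of enaminone 12. The neighbouring route, an oxalate Claisen condensation with acid-mediated cyclodehydration, would put the MOM ethers and the carbinol through hot acid and would still have to place bromine at C3 in competition with C8 of ring A. Bromocyclisation of 12 puts the halogen on the enaminone alpha carbon under neutral conditions, and the bromine then acidifies C2–H for lithiation and carboxylation (14). The forward steps must keep the halogen to one equivalent and the amide base hindered and cold.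

In 11 the aryl–acetyl bond is the one to cut, but Friedel–Crafts and Fries chemistry are excluded by the acetals and the carbinol. The acetyl group is therefore traced through carbinol 10 to aldehyde 9, which arises by magnesium-mediated ortho-formylation of phenol 8. The symmetry of 8 is the point of the ring A plan: its two ortho positions are equivalent, and its free hydroxyl, the future O1, lies para to the chain, so the chain can end only on C6.

Phenol 8 is cut at the C–O bond para to the chain, which leads to arene 6. Sterically controlled C–H borylation (7) and oxidation reach exactly this position, the only ring C–H without an ortho neighbour. The alternative, a phloroglucinol aldehyde whose para hydroxyl must be masked selectively among three, has no reliable selectivity. Carbinol 6 comes from prenyl arene 5 by Markovnikov hydration, and 5 from the bis-MOM ether 2 of resorcinol (1) and prenyl bromide (3) by lithiation (4) between the two acetal oxygens.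

Chromenol 22 is traced back by removal of two hydrogens to enone 19, and from there through the O–C and C–C bonds of the pyran to cyclohexane-1,3-dione (16) and 3-methylbut-2-enal (17). Direct annulation of the enal onto resorcinol would give mainly the 7-hydroxy isomer, whereas the dione fixes the oxygen pattern before aromatisation. The forward steps are a Knoevenagel/electrocyclisation cascade (18) and a selenoxide dehydrogenation (20, 21).

## Roads not taken

Alternative 1: The cut is through the four C–CH3 bonds of the two CMe2 carbinol units, so both side arms are carried as lactones in bis-lactone A2: a dihydropyranone closed from the C6 chain onto O7 and a coumarin-type pyranone closed from C3' onto O4'. In the forward step excess MeLi with CeCl3 would add twice to each lactone carbonyl and open both rings to A1, which carries the saturated carbinol on ring A and a (Z)-3-hydroxy-3-methylbut-1-enyl arm next to a free 4'-hydroxyl. Acid-catalysed cyclodehydration of that allylic carbinol and loss of the 2'-O-MOM group would finish the synthesis.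
- Merits: the lactones protect O7 and O4' without extra groups, and both acid-labile carbinols appear only after all metal-mediated chemistry, whereas the chosen route carries the saturated carbinol from step 3.
- Weak points: A2 is itself a chromone, so methyllithium meets a further electrophile (conjugate addition at C2 opens ring C) and an acidic 5-hydroxyl. The coumarin can take the nucleophile at C4 instead of the carbonyl. The chromene must be closed by acid in the presence of the saturated carbinol flanked by two phenols. Above all, the disconnection does not address C3–C1', which must still be made on the way to A2 with ring B carrying a base-labile coumarin.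
- Comparison: against the late unveiling of the carbinols, the chosen plan sets the fact that a tertiary alcohol is inert to every reagent it meets before the last step, and that its key step solves the bond Alternative 1 leaves open.

Alternative 2: Ring B is built instead of brought in. The C1'–C6' and C2'–C3' bonds are cut, which leads to pyrano-fused 2-pyranone A4 as the diene and 3-alkynylchromone ynol ether A5 as the dienophile. Heating the two should give a bicyclic [4+2] adduct that loses CO2 to arene A3, with the chromene already fused and all ring B substituents in place. The polarisation is matched, since the nucleophilic carbon of the ynol ether (C1') meets the electrophilic C6 of the pyranone.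
- Merits: no substitution chemistry on an electron-rich ring B, a fully convergent union, and an end game of deprotections only, which is shorter than the four steps the chosen plan spends on opening and excising its bridge.
- Weak points: A4 carries a donor oxygen on C4 and a substituent on C3, so it is a sluggish diene that will need high temperature. A5 is an alkyl ynol ether with beta hydrogens in its 2-(trimethylsilyl)ethyl group and can fragment to a ketene by a retro-ene path at such temperatures. A5 also has to be assembled from a 3-halochromone and a fragile alkoxyacetylene.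
- Comparison: the chosen plan is longer after its key step, but both of its partners (15 and 22) are stable and easily made, and its bond formation is intramolecular at 110 °C within a known reaction class.

Alternative 3: The cut is through O1–C8a and C4–C4a, so ring C is formed last from an aryne of ring A, released from silyl triflate A7, and formyl arylacetate A8 that carries ring B. With CsF the enol oxygen of A8 should add to C8a, the aryne carbon remote from the 5-alkoxy group, and the resulting C4a anion should acylate on the ester to give protected isoflavone A6.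
- Merits: it is the most convergent of the four plans and uses the same symmetric ring A logic as the chosen route (A7 would derive from a silyl ether of phenol 8). The alkoxy group directs the nucleophile to the correct aryne carbon, fluoride is harmless to every functional group, and no bridging atom has to be removed, so it would be several steps shorter.
- Weak points: the enolate of a 1,3-dicarbonyl compound normally attacks an aryne through carbon, which leads to C-arylation and acyl–alkyl insertion instead of the chromone. Even after O-arylation the aryl anion can be quenched by the acidic C–H of a second molecule of A8 before it reaches the ester. A7 needs an ortho-silyl triflate placed next to a MOM ether.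
- Comparison: in step count Alternative 3 is clearly better. The chosen plan sets against this that each of its bond-forming steps follows a known course, whereas the annulation depends on an O-selectivity for which the substrate offers no control element.

Key step: step 13

Remark on the chemistry: the target has no stereocentre; 10 and 20 are racemic and their stereocentres vanish in the next operation, and 26 and 27 may show hindered rotation about C3–C1' without consequence for the target.

## Steps

Step 1
Reactants: 1 resorcinol (benzene-1,3-diol)
Product: 2 1,3-bis(methoxymethoxy)benzene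
Conditions: NaH, MOMCl, DMF, 0 °C to rt
Reagents that add atoms: chloromethyl methyl ether, COCCl
Why: Williamson-type alkylation of both phenoxides gives the bis-acetal; the MOM groups later serve as directing groups for lithiation and as the ring A protection.

Step 2
Reactants: 2 1,3-bis(methoxymethoxy)benzene; 3 1-bromo-3-methylbut-2-ene (prenyl bromide)
Product: 5 1,3-bis(methoxymethoxy)-2-(3-methylbut-2-en-1-yl)benzene, via 2-lithio arene 4 (not isolated)
Conditions: n-BuLi, THF, 0 °C; CuI (10 mol%), then 3, −78 °C to rt
Reagents that add atoms: none
Why: Directed ortho-metalation occurs at the carbon flanked by both acetal oxygens; copper-mediated SN2 allylation with 3 avoids the reverse-prenyl (SN2') product.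

Step 3
Reactants: 5 1,3-bis(methoxymethoxy)-2-(3-methylbut-2-en-1-yl)benzene
Product: 6 4-[2,6-bis(methoxymethoxy)phenyl]-2-methylbutan-2-ol
Conditions: Co(acac)2 (20 mol%), PhSiH3, O2 (1 atm), THF, rt; aq. Na2S2O3
Reagents that add atoms: dioxygen, O=O
Why: Mukaiyama hydration: hydrogen-atom transfer from a cobalt hydride to the trisubstituted alkene gives the tertiary radical, which is trapped by O2 and reduced to the Markovnikov alcohol; the neutral conditions leave the acetals intact.

Step 4
Reactants: 6 4-[2,6-bis(methoxymethoxy)phenyl]-2-methylbutan-2-ol
Product: 8 4-(3-hydroxy-3-methylbutyl)-3,5-bis(methoxymethoxy)phenol, via aryl pinacol boronate 7 (not isolated)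
Conditions: [Ir(OMe)(cod)]2 (1.5 mol%), 4,4'-di-tert-butyl-2,2'-bipyridine (3 mol%), B2pin2, THF, 80 °C; then 30% H2O2, aq. NaOH, 0 °C
Reagents that add atoms: hydrogen peroxide, OO
Why: Iridium-catalysed aromatic C–H borylation is sterically controlled, and of the three ring C–H bonds only the one para to the chain has no ortho substituent; basic peroxide oxidises the boronate to the symmetric phenol, and the tertiary hydroxyl is only transiently O-borylated.

Step 5
Reactants: 8 4-(3-hydroxy-3-methylbutyl)-3,5-bis(methoxymethoxy)phenol
Product: 9 2-hydroxy-5-(3-hydroxy-3-methylbutyl)-4,6-bis(methoxymethoxy)benzaldehyde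
Conditions: MgCl2, Et3N, (CH2O)n, MeCN, 80 °C
Reagents that add atoms: formaldehyde (as paraformaldehyde), C=O
Why: Casnati–Skattebøl ortho-formylation: the magnesium phenoxide delivers formaldehyde to the ortho carbon and a second formaldehyde oxidises the benzylic alkoxide. The two ortho positions of 8 are equivalent, so one aldehyde forms and the 6- versus 8-alkyl question is settled here.

Step 6
Reactants: 9 2-hydroxy-5-(3-hydroxy-3-methylbutyl)-4,6-bis(methoxymethoxy)benzaldehyde
Product: 10 2-(1-hydroxyethyl)-4-(3-hydroxy-3-methylbutyl)-3,5-bis(methoxymethoxy)phenol (racemic)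
Conditions: MeMgBr (3.5 equiv), THF, −20 to 0 °C; aq. NH4Cl; used crude
Reagents that add atoms: methylmagnesium bromide, C[Mg]Br
Why: Grignard addition to the aldehyde after deprotonation of the phenol and the tertiary alcohol; the new carbinol centre forms as a racemate and is erased in step 7. The crude product is carried on without chromatography because the electron-rich benzylic carbinol ionises readily.

Step 7
Reactants: 10 2-(1-hydroxyethyl)-4-(3-hydroxy-3-methylbutyl)-3,5-bis(methoxymethoxy)phenol
Product: 11 1-[2-hydroxy-5-(3-hydroxy-3-methylbutyl)-4,6-bis(methoxymethoxy)phenyl]ethan-1-one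
Conditions: MnO2 (activated, excess), CH2Cl2, rt
Reagents that add atoms: none
Why: MnO2 oxidation of a benzylic alcohol gives the hydrogen-bonded ortho-hydroxyacetophenone; the aliphatic tertiary alcohol cannot be oxidised.

Step 8
Reactants: 11 1-[2-hydroxy-5-(3-hydroxy-3-methylbutyl)-4,6-bis(methoxymethoxy)phenyl]ethan-1-one
Product: 13 3-bromo-6-(3-hydroxy-3-methylbutyl)-5,7-bis(methoxymethoxy)-4H-chromen-4-one, via enaminone 12 (not isolated)
Conditions: Me2NCH(OMe)2, toluene, 90 °C; evaporate; Br2 (1.0 equiv), CHCl3, 0 °C
Reagents that add atoms: N,N-dimethylformamide dimethyl acetal, COC(OC)N(C)C; bromine, BrBr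
Why: Condensation of the methyl ketone with the amide acetal gives the ortho-hydroxyaryl enaminone, whose alpha carbon is brominated far faster than ring A. The phenol then adds to the iminium carbon and dimethylamine is expelled (enaminone halocyclisation to a 3-halochromone), so no acid is needed and the acetals survive.

Step 9
Reactants: 13 3-bromo-6-(3-hydroxy-3-methylbutyl)-5,7-bis(methoxymethoxy)-4H-chromen-4-one
Product: 15 3-bromo-6-(3-hydroxy-3-methylbutyl)-5,7-bis(methoxymethoxy)-4-oxo-4H-chromene-2-carboxylic acid, via C2-lithio chromone 14 (not isolated)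
Conditions: lithium 2,2,6,6-tetramethylpiperidide (2.5 equiv), THF, −78 °C; CO2; cold 0.5 M HCl to pH 3
Reagents that add atoms: carbon dioxide, O=C=O
Why: After the alkoxide has formed, the hindered amide removes C2–H, which is alpha to the ring oxygen and acidified by the adjacent bromine (as in the alpha-lithiation of 3-bromofurans), and the vinyllithium is carboxylated. The low temperature suppresses loss of LiBr and addition to the pyranone.

Step 10
Reactants: 16 cyclohexane-1,3-dione; 17 3-methylbut-2-enal
Product: 19 2,2-dimethyl-2,6,7,8-tetrahydro-5H-chromen-5-one, via oxatriene 18 (not isolated)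
Conditions: ethylenediammonium diacetate (10 mol%), MeOH, rt to 50 °C
Reagents that add atoms: none
Why: Knoevenagel condensation gives the 2-alkylidene dione 18, which closes by 6π oxa-electrocyclisation (formal [3+3] annulation) to the 2,2-dimethylpyran.

Step 11
Reactants: 19 2,2-dimethyl-2,6,7,8-tetrahydro-5H-chromen-5-one
Product: 22 2,2-dimethyl-2H-chromen-5-ol, via 6-phenylselanyl ketone 20 (not isolated), via dienone 21 (not isolated)
Conditions: lithium diisopropylamide, THF, −78 °C; PhSeCl; then 30% H2O2, pyridine, 0 °C to rt
Reagents that add atoms: none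
Why: Kinetic alpha'-deprotonation of the vinylogous ester and selenenylation give racemic 20; selenoxide syn-elimination forms dienone 21, which tautomerises to the phenol. The ring is aromatised without touching the chromene double bond.

Step 12
Reactants: 15 3-bromo-6-(3-hydroxy-3-methylbutyl)-5,7-bis(methoxymethoxy)-4-oxo-4H-chromene-2-carboxylic acid; 22 2,2-dimethyl-2H-chromen-5-ol
Product: 23 2,2-dimethyl-2H-chromen-5-yl 3-bromo-6-(3-hydroxy-3-methylbutyl)-5,7-bis(methoxymethoxy)-4-oxo-4H-chromene-2-carboxylate
Conditions: EDC·HCl, DMAP, CH2Cl2, 0 °C to rt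
Reagents that add atoms: none
Why: Steglich esterification: the carbodiimide-activated acid is transferred by DMAP to the phenol; the tertiary alcohol is too hindered to compete and the medium stays neutral.

Step 13
Reactants: 23 2,2-dimethyl-2H-chromen-5-yl 3-bromo-6-(3-hydroxy-3-methylbutyl)-5,7-bis(methoxymethoxy)-4-oxo-4H-chromene-2-carboxylate
Product: 24 lactone of 3-(5-hydroxy-2,2-dimethyl-2H-chromen-6-yl)-6-(3-hydroxy-3-methylbutyl)-5,7-bis(methoxymethoxy)-4-oxo-4H-chromene-2-carboxylic acid (C2 carboxyl esterified by the chromene 5-oxygen; six-membered ring)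
Conditions: Pd(OAc)2 (10 mol%), PCy3·HBF4 (20 mol%), K2CO3 (2 equiv), t-BuCO2H (30 mol%), DMA, 110 °C
Reagents that add atoms: none
Why: Zerovalent palladium formed from Pd(OAc)2 and the phosphine inserts into the C3–Br bond, which is activated as a vinylogous acyl bromide. The ester tether then holds the divalent palladium beside C6–H of the chromenyl ring (C1' of the target), and carboxylate-assisted concerted metalation–deprotonation gives a seven-membered palladacycle. Reductive elimination forms the C3–C1' bond and closes the six-membered lactone, the only ring formed; it closes by C–C bond formation between two sp2 carbons and creates no stereocentre. The closest known reaction type is the palladium-catalysed intramolecular direct arylation of aryl 2-halobenzoates to benzo[c]chromen-6-ones (lactone-bridged biaryl coupling). Site selectivity on ring B is fixed by the tether, since of the two carbons ortho to the ester oxygen only C6 carries hydrogen. The chromene C4–H and the chromene olefin could be reached only through a seven-membered carbocycle, so vinylic arylation and Heck insertion should be slower than the six-membered closure. The step needs the less stable s-cis rotamer of the aryl ester, hence the temperature, and dry carbonate so that the activated ester is not cleaved before it cyclises; the MOM ethers and the tertiary alcohol are inert.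

Step 14
Reactants: 24 lactone-bridged isoflavone
Product: 26 methyl 6-(3-hydroxy-3-methylbutyl)-5,7-bis(methoxymethoxy)-3-[5-(methoxymethoxy)-2,2-dimethyl-2H-chromen-6-yl]-4-oxo-4H-chromene-2-carboxylate, via ring-opened phenoxide methyl ester 25 (not isolated)
Conditions: K2CO3, MeOH–THF, 0 °C; evaporate; MOMCl, DMF, 0 °C to rt
Reagents that add atoms: methanol, CO; chloromethyl methyl ether, COCCl
Why: Methoxide opens the activated aryl ester lactone to the methyl ester and the phenoxide, which is a much weaker base than methoxide, so the open form dominates. O-Alkylation with MOMCl then caps the 2'-oxygen and blocks re-lactonisation in the acidic steps that follow.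

Step 15
Reactants: 26 methyl ester
Product: 27 6-(3-hydroxy-3-methylbutyl)-5,7-bis(methoxymethoxy)-3-[5-(methoxymethoxy)-2,2-dimethyl-2H-chromen-6-yl]-4-oxo-4H-chromene-2-carboxylic acid
Conditions: LiOH·H2O, THF–H2O, 0 °C to rt; cold 0.5 M HCl to pH 3
Reagents that add atoms: lithium hydroxide, [Li+].[OH-]
Why: Saponification of the electron-poor chromone-2-carboxylate at low temperature should be faster than hydroxide attack at C2 of the pyranone; brief cold acidification to pH 3 leaves the acetals intact.

Step 16
Reactants: 27 chromone-2-carboxylic acid
Product: 28 6-(3-hydroxy-3-methylbutyl)-5,7-bis(methoxymethoxy)-3-[5-(methoxymethoxy)-2,2-dimethyl-2H-chromen-6-yl]-4H-chromen-4-one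
Conditions: Ag2CO3 (15 mol%), AcOH (5 mol%), DMSO, 110 °C
Reagents that add atoms: none
Why: Silver-catalysed protodecarboxylation of a heteroaromatic acid with an alpha heteroatom: the monovalent silver carboxylate loses CO2 to a C2–silver species that is protonated. Chromone-2-carboxylic acids also decarboxylate thermally, the classical exit from 2-carboxyisoflavones, and the capped 2'-oxygen cannot re-lactonise.

Step 17
Reactants: 28 tris-MOM isoflavone
Product: 29 Kanzonol T, 5,7-dihydroxy-3-(5-hydroxy-2,2-dimethyl-2H-chromen-6-yl)-6-(3-hydroxy-3-methylbutyl)-4H-chromen-4-one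
Conditions: 3 M aq. HCl, MeOH–THF, rt to 40 °C
Reagents that add atoms: none
Why: Acid-catalysed acetal exchange with methanol removes the three aryl MOM ethers, the chelated 5-O-MOM first; dilute acid near room temperature is chosen so that the tertiary carbinol and the chromene are not ionised.

## Compound list

1 | resorcinol (benzene-1,3-diol) | Oc1cccc(O)c1 | starting material
2 | 1,3-bis(methoxymethoxy)benzene | COCOc1cccc(OCOC)c1 | intermediate
3 | 1-bromo-3-methylbut-2-ene (prenyl bromide) | CC(C)=CCBr | starting material
4 | 2-lithio-1,3-bis(methoxymethoxy)benzene (not isolated) | [Li]c1c(OCOC)cccc1OCOC | intermediate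
5 | 1,3-bis(methoxymethoxy)-2-(3-methylbut-2-en-1-yl)benzene | COCOc1cccc(OCOC)c1CC=C(C)C | intermediate
6 | 4-[2,6-bis(methoxymethoxy)phenyl]-2-methylbutan-2-ol | COCOc1cccc(OCOC)c1CCC(C)(C)O | intermediate
7 | 4-[2,6-bis(methoxymethoxy)-4-(4,4,5,5-tetramethyl-1,3,2-dioxaborolan-2-yl)phenyl]-2-methylbutan-2-ol (not isolated) | COCOc1cc(B2OC(C)(C)C(C)(C)O2)cc(OCOC)c1CCC(C)(C)O | intermediate
8 | 4-(3-hydroxy-3-methylbutyl)-3,5-bis(methoxymethoxy)phenol | COCOc1cc(O)cc(OCOC)c1CCC(C)(C)O | intermediate
9 | 2-hydroxy-5-(3-hydroxy-3-methylbutyl)-4,6-bis(methoxymethoxy)benzaldehyde | O=Cc1c(O)cc(OCOC)c(CCC(C)(C)O)c1OCOC | intermediate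
10 | 2-(1-hydroxyethyl)-4-(3-hydroxy-3-methylbutyl)-3,5-bis(methoxymethoxy)phenol (racemic) | CC(O)c1c(O)cc(OCOC)c(CCC(C)(C)O)c1OCOC | intermediate
11 | 1-[2-hydroxy-5-(3-hydroxy-3-methylbutyl)-4,6-bis(methoxymethoxy)phenyl]ethan-1-one | CC(=O)c1c(O)cc(OCOC)c(CCC(C)(C)O)c1OCOC | intermediate
12 | (E)-3-(dimethylamino)-1-[2-hydroxy-5-(3-hydroxy-3-methylbutyl)-4,6-bis(methoxymethoxy)phenyl]prop-2-en-1-one (not isolated) | CN(C)/C=C/C(=O)c1c(O)cc(OCOC)c(CCC(C)(C)O)c1OCOC | intermediate
13 | 3-bromo-6-(3-hydroxy-3-methylbutyl)-5,7-bis(methoxymethoxy)-4H-chromen-4-one | CC(C)(O)CCc1c(OCOC)cc2occ(Br)c(=O)c2c1OCOC | intermediate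
14 | C2-lithio derivative of 13 as its lithium alkoxide (not isolated) | CC(C)(O[Li])CCc1c(OCOC)cc2oc([Li])c(Br)c(=O)c2c1OCOC | intermediate
15 | 3-bromo-6-(3-hydroxy-3-methylbutyl)-5,7-bis(methoxymethoxy)-4-oxo-4H-chromene-2-carboxylic acid | CC(C)(O)CCc1c(OCOC)cc2oc(C(=O)O)c(Br)c(=O)c2c1OCOC | intermediate
16 | cyclohexane-1,3-dione | O=C1CCCC(=O)C1 | starting material
17 | 3-methylbut-2-enal | CC(C)=CC=O | starting material
18 | 2-(3-methylbut-2-en-1-ylidene)cyclohexane-1,3-dione (not isolated) | CC(C)=CC=C1C(=O)CCCC1=O | intermediate
19 | 2,2-dimethyl-2,6,7,8-tetrahydro-5H-chromen-5-one | O=C1CCCC2=C1C=CC(C)(C)O2 | intermediate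
20 | 2,2-dimethyl-6-(phenylselanyl)-2,6,7,8-tetrahydro-5H-chromen-5-one (racemic, not isolated) | O=C1C([Se]c3ccccc3)CCC2=C1C=CC(C)(C)O2 | intermediate
21 | 2,2-dimethyl-2,8-dihydro-5H-chromen-5-one, keto tautomer of 22 (not isolated) | O=C1C=CCC2=C1C=CC(C)(C)O2 | intermediate
22 | 2,2-dimethyl-2H-chromen-5-ol | Oc1cccc2OC(C)(C)C=Cc12 | intermediate
23 | 2,2-dimethyl-2H-chromen-5-yl 3-bromo-6-(3-hydroxy-3-methylbutyl)-5,7-bis(methoxymethoxy)-4-oxo-4H-chromene-2-carboxylate | CC(C)(O)CCc1c(OCOC)cc2oc(C(=O)Oc3cccc4OC(C)(C)C=Cc34)c(Br)c(=O)c2c1OCOC | intermediate
24 | lactone-bridged isoflavone: lactone of 3-(5-hydroxy-2,2-dimethyl-2H-chromen-6-yl)-6-(3-hydroxy-3-methylbutyl)-5,7-bis(methoxymethoxy)-4-oxo-4H-chromene-2-carboxylic acid (ester oxygen on C2', carboxyl carbon on C2) | CC(C)(O)CCc1c(OCOC)cc2oc3c(c(=O)c2c1OCOC)-c1ccc2OC(C)(C)C=Cc2c1OC3=O | intermediate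
25 | methyl 3-(5-hydroxy-2,2-dimethyl-2H-chromen-6-yl)-6-(3-hydroxy-3-methylbutyl)-5,7-bis(methoxymethoxy)-4-oxo-4H-chromene-2-carboxylate, formed as its potassium phenoxide (not isolated) | COC(=O)c1oc2cc(OCOC)c(CCC(C)(C)O)c(OCOC)c2c(=O)c1-c1ccc2OC(C)(C)C=Cc2c1O | intermediate
26 | methyl 6-(3-hydroxy-3-methylbutyl)-5,7-bis(methoxymethoxy)-3-[5-(methoxymethoxy)-2,2-dimethyl-2H-chromen-6-yl]-4-oxo-4H-chromene-2-carboxylate | COC(=O)c1oc2cc(OCOC)c(CCC(C)(C)O)c(OCOC)c2c(=O)c1-c1ccc2OC(C)(C)C=Cc2c1OCOC | intermediate
27 | 6-(3-hydroxy-3-methylbutyl)-5,7-bis(methoxymethoxy)-3-[5-(methoxymethoxy)-2,2-dimethyl-2H-chromen-6-yl]-4-oxo-4H-chromene-2-carboxylic acid | OC(=O)c1oc2cc(OCOC)c(CCC(C)(C)O)c(OCOC)c2c(=O)c1-c1ccc2OC(C)(C)C=Cc2c1OCOC | intermediate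
28 | 6-(3-hydroxy-3-methylbutyl)-5,7-bis(methoxymethoxy)-3-[5-(methoxymethoxy)-2,2-dimethyl-2H-chromen-6-yl]-4H-chromen-4-one | CC(C)(O)CCc1c(OCOC)cc2occ(-c3ccc4OC(C)(C)C=Cc4c3OCOC)c(=O)c2c1OCOC | intermediate
29 | Kanzonol T, 5,7-dihydroxy-3-(5-hydroxy-2,2-dimethyl-2H-chromen-6-yl)-6-(3-hydroxy-3-methylbutyl)-4H-chromen-4-one | CC(C)(O)CCc1c(O)cc2occ(-c3ccc4c(c3O)C=CC(C)(C)O4)c(=O)c2c1O | target

## Step count and least certain steps

Total step count: 17. Longest linear sequence: 15 steps (steps 1–9 and 12–17 from resorcinol); the chromenol branch is 2 steps (10 and 11).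

Step 13 (key step). Most likely failure: the activated aryl ester is cleaved by carbonate, pivalate or traces of water before it cyclises, or the cyclisation is slow because the ester must adopt its less stable rotamer, so that protodebromination or insertion into the chromene olefin takes over. Fallback (from 22 and 13, returning at 28): the bridge is given up and the same bond is made by Suzuki–Miyaura coupling. Chromenol 22 would be protected (MOMCl, i-Pr2NEt, CH2Cl2) as 5-(methoxymethoxy)-2,2-dimethyl-2H-chromene F1, lithiated ortho to the acetal oxygen (n-BuLi, THF, 0 °C) and borylated with 2-isopropoxy-4,4,5,5-tetramethyl-1,3,2-dioxaborolane to 2-[5-(methoxymethoxy)-2,2-dimethyl-2H-chromen-6-yl]-4,4,5,5-tetramethyl-1,3,2-dioxaborolane F2. Coupling of F2 with bromochromone 13 (Pd(dppf)Cl2, K2CO3, dioxane–water, 80 °C) would give 28 directly and bypass steps 9 and 12–16.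

Step 9. Most likely failure: addition of the amide base to C2 or C4 of the pyranone, condensation of the C2-lithio species with unreacted chromone, or loss of lithium bromide on warming, each of which consumes the bromochromone before carboxylation. Fallback (from 11, returning at 15): classical chromone-2-carboxylate chemistry. Claisen condensation of 11 with diethyl oxalate (NaOEt, EtOH–THF) would give ethyl 4-[2-hydroxy-5-(3-hydroxy-3-methylbutyl)-4,6-bis(methoxymethoxy)phenyl]-2,4-dioxobutanoate F3. N-Bromosuccinimide (CH2Cl2, 0 °C) would brominate its enolised methylene to ethyl 3-bromo-4-[2-hydroxy-5-(3-hydroxy-3-methylbutyl)-4,6-bis(methoxymethoxy)phenyl]-2,4-dioxobutanoate F4. Buffered cyclodehydration (pyridinium p-toluenesulfonate, toluene, molecular sieves, 70 °C) would close ethyl 3-bromo-6-(3-hydroxy-3-methylbutyl)-5,7-bis(methoxymethoxy)-4-oxo-4H-chromene-2-carboxylate F5, and Me3SnOH in 1,2-dichloroethane would release acid 15 without hydroxide.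

Step 6. Most likely failure: ionisation of the electron-rich ortho-hydroxybenzylic carbinol during work-up (ortho-quinone methide formation and oligomerisation) before it can be oxidised in step 7. Fallback (from 8, returning at 11): the acetyl group is introduced by directed metalation. Phenol 8 would be benzylated (BnBr, K2CO3, DMF) to 4-[4-(benzyloxy)-2,6-bis(methoxymethoxy)phenyl]-2-methylbutan-2-ol F6, lithiated between the benzyloxy and MOM groups (n-BuLi, 2.2 equiv, THF, 0 °C) and acylated with N-methoxy-N-methylacetamide to 1-[2-(benzyloxy)-5-(3-hydroxy-3-methylbutyl)-4,6-bis(methoxymethoxy)phenyl]ethan-1-one F7. Hydrogenolysis (H2, palladium on carbon, EtOAc) would give 11.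

Step 14. Most likely failure: re-closure of the lactone while methanol is removed, incomplete alkylation of the hindered 2'-phenoxide, or methoxide addition to C2 of the chromone. Fallback (from 24, returning at 27): LiOH in THF–water would open 24 to dilithium 3-(2,2-dimethyl-5-oxido-2H-chromen-6-yl)-6-(3-hydroxy-3-methylbutyl)-5,7-bis(methoxymethoxy)-4-oxo-4H-chromene-2-carboxylate F8, in which a carboxylate instead of an ester faces the phenoxide, so re-closure is impossible. After drying, MOMCl and i-Pr2NEt in DMF would alkylate both oxygens to methoxymethyl 6-(3-hydroxy-3-methylbutyl)-5,7-bis(methoxymethoxy)-3-[5-(methoxymethoxy)-2,2-dimethyl-2H-chromen-6-yl]-4-oxo-4H-chromene-2-carboxylate F9, whose acyl acetal alone is cleaved by cold aqueous LiOH to give 27.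

Step 17. Most likely failure: acid-promoted ionisation of the tertiary carbinol with capture by the 5- or 7-hydroxyl (chroman closure) or by methanol, or acid opening of the chromene, before the last acetal is gone. Fallback (from 28, returning at 29): protic acid is avoided. TMSOTf with 2,2'-bipyridyl in MeCN would exchange the aryl acetals for silyl ethers and silylate the carbinol, giving 3-[2,2-dimethyl-5-(trimethylsilyloxy)-2H-chromen-6-yl]-6-[3-methyl-3-(trimethylsilyloxy)butyl]-5,7-bis(trimethylsilyloxy)-4H-chromen-4-one F10, and buffered fluoride (Bu4NF, AcOH, THF, 0 °C) would then release 29.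

## Further compounds

F1 | step 13 | 5-(methoxymethoxy)-2,2-dimethyl-2H-chromene | COCOc1cccc2OC(C)(C)C=Cc12
F2 | step 13 | 2-[5-(methoxymethoxy)-2,2-dimethyl-2H-chromen-6-yl]-4,4,5,5-tetramethyl-1,3,2-dioxaborolane | COCOc1c(B3OC(C)(C)C(C)(C)O3)ccc2OC(C)(C)C=Cc12
F3 | step 9 | ethyl 4-[2-hydroxy-5-(3-hydroxy-3-methylbutyl)-4,6-bis(methoxymethoxy)phenyl]-2,4-dioxobutanoate | CCOC(=O)C(=O)CC(=O)c1c(O)cc(OCOC)c(CCC(C)(C)O)c1OCOC
F4 | step 9 | ethyl 3-bromo-4-[2-hydroxy-5-(3-hydroxy-3-methylbutyl)-4,6-bis(methoxymethoxy)phenyl]-2,4-dioxobutanoate (racemic) | CCOC(=O)C(=O)C(Br)C(=O)c1c(O)cc(OCOC)c(CCC(C)(C)O)c1OCOC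
F5 | step 9 | ethyl 3-bromo-6-(3-hydroxy-3-methylbutyl)-5,7-bis(methoxymethoxy)-4-oxo-4H-chromene-2-carboxylate | CCOC(=O)c1oc2cc(OCOC)c(CCC(C)(C)O)c(OCOC)c2c(=O)c1Br
F6 | step 6 | 4-[4-(benzyloxy)-2,6-bis(methoxymethoxy)phenyl]-2-methylbutan-2-ol | COCOc1cc(OCc2ccccc2)cc(OCOC)c1CCC(C)(C)O
F7 | step 6 | 1-[2-(benzyloxy)-5-(3-hydroxy-3-methylbutyl)-4,6-bis(methoxymethoxy)phenyl]ethan-1-one | CC(=O)c1c(OCc2ccccc2)cc(OCOC)c(CCC(C)(C)O)c1OCOC
F8 | step 14 | dilithium 3-(2,2-dimethyl-5-oxido-2H-chromen-6-yl)-6-(3-hydroxy-3-methylbutyl)-5,7-bis(methoxymethoxy)-4-oxo-4H-chromene-2-carboxylate | [Li+].[Li+].[O-]C(=O)c1oc2cc(OCOC)c(CCC(C)(C)O)c(OCOC)c2c(=O)c1-c1ccc2OC(C)(C)C=Cc2c1[O-]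
F9 | step 14 | methoxymethyl 6-(3-hydroxy-3-methylbutyl)-5,7-bis(methoxymethoxy)-3-[5-(methoxymethoxy)-2,2-dimethyl-2H-chromen-6-yl]-4-oxo-4H-chromene-2-carboxylate | COCOC(=O)c1oc2cc(OCOC)c(CCC(C)(C)O)c(OCOC)c2c(=O)c1-c1ccc2OC(C)(C)C=Cc2c1OCOC
F10 | step 17 | 3-[2,2-dimethyl-5-(trimethylsilyloxy)-2H-chromen-6-yl]-6-[3-methyl-3-(trimethylsilyloxy)butyl]-5,7-bis(trimethylsilyloxy)-4H-chromen-4-one | CC(C)(O[Si](C)(C)C)CCc1c(O[Si](C)(C)C)cc2occ(-c3ccc4OC(C)(C)C=Cc4c3O[Si](C)(C)C)c(=O)c2c1O[Si](C)(C)C
A1 | alternative 1 | 2'-O-MOM seco-Kanzonol T with a (Z)-3-hydroxy-3-methylbut-1-enyl group on C3' and a free 4'-hydroxyl | CC(C)(O)CCc1c(O)cc2occ(-c3ccc(O)c(/C=C\C(C)(C)O)c3OCOC)c(=O)c2c1O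
A2 | alternative 1 | bis-lactone: 5-hydroxyisoflavone with a dihydropyranone fused across C6 and O7 and a pyran-2-one (coumarin) fused across C3' and O4', 2'-O-MOM | O=C1CCc2c(O1)cc1occ(-c3ccc4oc(=O)ccc4c3OCOC)c(=O)c1c2O
A3 | alternative 2 | 5,7-bis(MOM), 2'-O-[2-(trimethylsilyl)ethyl], chain-O-triethylsilyl Kanzonol T | CC(C)(O[Si](CC)(CC)CC)CCc1c(OCOC)cc2occ(-c3ccc4OC(C)(C)C=Cc4c3OCC[Si](C)(C)C)c(=O)c2c1OCOC
A4 | alternative 2 | 2,2-dimethyl-2H,5H-pyrano[4,3-b]pyran-5-one | O=c1occc2OC(C)(C)C=Cc12
A5 | alternative 2 | 5,7-bis(methoxymethoxy)-6-[3-methyl-3-(triethylsilyloxy)butyl]-3-{[2-(trimethylsilyl)ethoxy]ethynyl}-4H-chromen-4-one | CC(C)(O[Si](CC)(CC)CC)CCc1c(OCOC)cc2occ(C#COCC[Si](C)(C)C)c(=O)c2c1OCOC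
A6 | alternative 3 | 5,7,2'-tris(MOM), chain-O-triethylsilyl Kanzonol T | CC(C)(O[Si](CC)(CC)CC)CCc1c(OCOC)cc2occ(-c3ccc4OC(C)(C)C=Cc4c3OCOC)c(=O)c2c1OCOC
A7 | alternative 3 | 3,5-bis(methoxymethoxy)-4-[3-methyl-3-(triethylsilyloxy)butyl]-2-(trimethylsilyl)phenyl trifluoromethanesulfonate | CC(C)(O[Si](CC)(CC)CC)CCc1c(OCOC)cc(OS(=O)(=O)C(F)(F)F)c([Si](C)(C)C)c1OCOC
A8 | alternative 3 | methyl 2-[5-(methoxymethoxy)-2,2-dimethyl-2H-chromen-6-yl]-3-oxopropanoate | COC(=O)C(C=O)c1ccc2OC(C)(C)C=Cc2c1OCOC
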